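Slowness comes first: how long does one E wait before it reacts in a flask charged with half the E of the south-east run?

| flask | E | remark | time |
|---|---|---|---|
| south-east | 0.12 M | run made earlier |  |
| flask | 0.060 M |  | 12 h |

south-east run (percent of the E charged)

| time / h | J / % | E / % |
|---|---|---|
| 0.417 | 27.8 | 71.8 |
| 1.33 | 50.5 | 44.1 |
| 2.50 | 59.5 | 29.9 |
| 4.00 | 61.1 | 20.3 |

(each reading ± 0.5 percentage points)

- a species is counted by the E in it: one J or X or Z counts as two
- amounts and yields of J count X too
- given per volume of solution although it is solid: X
- candidate steps: X <-> J; 2 E -> J; J <-> Z

* amount of J in percent of the E charged, at 40 min, 3.0 h and 12 h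

Which fork does an E meet first? Among the candidate steps, E appears in one, where two E give one J, so it stays E or leaves by that step.

And its chance of staying? It needs a partner, and partners thin out as E falls. So the reciprocal of f, the share still E at time t, starts at one and climbs in a straight line of slope s. At the south-east reading nearest half, that slope is 0.953 h⁻¹; the last reading gives 0.982 h⁻¹.

Does that slope carry over to the flask? No: at one rate constant the slope of a second-order decay goes with the charge, so the flask has 0.477 h⁻¹. I call this s the pace of E, the hourly climb of the reciprocal of its surviving share. Half of the E in the flask then lasts 2.10 h.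

What do you commit to? Whatever has left E is J or Z, with X counted in J, so in the flask J plus Z is one minus f: 24.1%, 58.8% and 85.1% at the asked times.

But that is J plus Z. Where is the weak spot? It is the second fork, J to Z. In the south-east run the gap in the balance reaches 18.6% at 4.00 h, and I cannot read a way back from that, so I leave the split open.

The forecast does split it, giving J as 23.2%, 45.5% and 29%, and it adds: “The 12 h value is uncertain because the reversibility of J ⇌ Z is unseen.”

The flask gives J as 23.2%, 49.2% and 52.5%.

    X ⇌ J, rate k1*(cs1 - [J]) while solid is left; crystals form when [J] > cs1 (solubility = 36.0 mM, k = 0.782 h⁻¹)
    2 E → J (k = 3.98 M⁻¹ h⁻¹)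
    J ⇌ Z (K = 0.780, k = 0.112 h⁻¹)

At 12 h the forecast stands 24 percentage points below the flask. In the flask the backward turnover on the path from J to Z is 50% of the forward one, and the relaxation half-life of dissolved J and Z by that step alone, both ways together, is 2.71 h, shorter than the 12 h of the flask. Used once more, s leaves 14.9% as E at 12 h, and the flask holds 15% of E. Of the 85.1% gone from E by then, the flask shows 52.5% as J and 32.6% as Z.

All runs are simulated for substances that don't exist; the scatter is artificial.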